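## The problem

7-O-Methylluteone (14) is an isoflavone: benzene ring A is fused to the 4-pyranone ring C, the resorcinol ring B sits on C3, and C2 carries only hydrogen. It has no stereocentre, so the whole task is regiochemistry and telling four oxygens apart. Ring A is a fully differentiated phloroglucinol (O1 in the ring, O5 a free phenol hydrogen-bonded to the C4 carbonyl, O7 a methyl ether) and carries the prenyl group at C6, between O5 and O7, while the electronically similar C8 stays free. The prenyl group is the fragile part: acid closes it onto the 5-hydroxyl to a dimethyldihydropyran, and electrophilic oxidants, Lewis acids and hydrogenation all attack the alkene, which limits both when it can be introduced and which protecting groups may still be present afterwards. The pyranone is a vinylogous ester that hydroxide opens at C2, and the 2'-oxygen of ring B lies within reach of C2 and will attack an electrophilic centre generated there. Two features make a short route possible. First, the C2-C3-C4 unit with the aryl group on the middle carbon next to the carbonyl is the three-carbon chain of a chalcone after a 1,2-shift of ring B from the β- to the α-carbon, with O1 supplied by a ring A phenol ortho to the acyl group. Second, C6 is the only hydrogen-bearing carbon ortho to O5 (the other neighbour is the ring-fusion carbon C4a), so an allyl group delivered from O5 by a [3,3] shift can only arrive at C6.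

## Retrosynthesis

**14 from 13.** The last disconnection is of the two O-CH2OMe bonds on ring B. O2' and O4' must be masked, because the step that brings in the prenyl carbons through O5 needs O5 as the only free hydroxyl. Methoxymethyl ethers are preferred to benzyl ethers here: they leave in dilute methanolic acid, whereas benzyl ethers would need hydrogenolysis or a boron halide, neither of which the prenyl alkene tolerates. 13 differs from the target only by these two acetals. The forward step needs acid mild enough not to add O5 to the alkene.

**13 from 11.** The C6-C1'' bond is cut by a retro-Claisen disconnection to the 5-O-(1,1-dimethylallyl) ether 11. The neighbouring choices are weaker. Direct C-prenylation of a 5-hydroxy-7-methoxyisoflavone would give C6, C8 and O-alkylated material. Cross-coupling of a 6-halide rests on a C6/C8-selective halogenation beside an electron-rich ring B. The sigmatropic route has its regiochemistry fixed by the skeleton: C6 is the only ortho carbon with a hydrogen, and the tertiary terminus of the ether becomes the far end of the chain, so the normal prenyl group results. 11 has no C-C bond from the side chain to ring A, so the problem becomes the making of an aryl tertiary-alkyl ether.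

**11 from 10, and 10 from 8 and 9.** The tertiary allyl ether is taken back to the propargyl ether 10 (semi-hydrogenation), and 10 to phenol 8 and 3-chloro-3-methylbut-1-yne 9. The propargylic chloride is preferred to a prenyl-type electrophile because copper catalysis makes it react at its tertiary carbon only, which places the oxygen on the quaternary carbon as the [3,3] shift requires. This is the most demanding bond of the endgame: O5 is held by the C4 carbonyl and is hindered, so the forward reaction needs a base strong enough to break that hydrogen bond.

**8 from 7, and 7 from 6.** 8 comes from triol 7 by etherification of the two unchelated phenols, and 7 from the tribenzyl ether 6 by hydrogenolysis. The exchange costs two steps, but each group fits its task. Benzyl survives KOH, HNO3 and warm methanolic HCl, keeps O2' out of the ring closure, and is removed while no alkene is present. The hydrogen bond of the 5-hydroxyl then separates O5 from O2' and O4' without further differentiation.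

**6 from 4 (key disconnection).** Cutting the C3-C1' and O1-C2 bonds of 6 leads to the 2'-hydroxychalcone 4, in which ring B is on the β-carbon and O1 is still a phenol. Compared with a deoxybenzoin plus a one-carbon unit, or a 3-halochromone plus an arylboron reagent, this cut needs no preformed aryl-C3 bond and no separate C2 synthon; both come from the aldehyde carbon of the ring B partner. Ring C, the aryl-C3 bond and the oxidation level of C2 are all set in the forward step, which runs through the dimethyl acetal 5. It requires migration of aryl rather than aroyl, an oxidant that finds no other alkene in the molecule, and ring closure by the ring A phenol alone.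

**4 from 2 and 3; 2 from 1.** The Cα=Cβ bond of 4 is an aldol disconnection to acetophenone 2 and 2,4-bis(benzyloxy)benzaldehyde 3. 2 comes from 2',6'-dihydroxy-4'-methoxyacetophenone 1 by one benzylation. Starting from 1 puts the methyl group on O7 from the outset. Because the two hydroxyls of 1 are equivalent, only one mono-ether can form; the oxygen left free becomes O1 and the benzylated one becomes O5.

## Roads not taken

**Alternative 1:** Ring C would be cut at C3-C4 and O1-C2, and the key-step product would be the tris-MOM isoflavone A1, one acid step from 14. Heating the prenylated benzodioxinone A2 should extrude its ketal fragment and leave the quinoketene A3. The morpholine enamine A4 of the ring B arylacetaldehyde would capture A3 at the ketene carbon (C3-C4) and at the ring oxygen (O1-C2), and loss of the amine would give A1.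
- Merits: it is convergent, uses no thallium and no redox change, and the prenyl group is in place before ring C forms, so the protecting-group exchange of the chosen route disappears.
- Weak points: A2 is a phloroglucinol carboxylic acid derivative with three differently treated oxygens and a prenyl group between two of them, so the regiochemical problem of the target is moved to an earlier, less biased ring. A4 derives from an electron-rich arylacetaldehyde that is prone to self-condensation. A3 needs temperatures well above 100 °C, where its capture by an enamine to a 3-arylchromone has little precedent and dimerisation competes. The final triple MOM removal meets the same acid-sensitive prenyl/5-hydroxyl pair as the chosen route.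
- Comparison: after fragment assembly this road is shorter. The chosen plan sets against that fragments that are bought or made in one step, a C6 regiochemistry enforced by a [3,3] shift, and a key step of long standing.

**Alternative 2:** Here ring A is the ring that is built. The product would be A5, the same compound as 13 of the chosen route, cut at C8-C8a and C4a-C5 into the 3-aryl-5-bromo-4-pyranone A6 and the 2-prenyl Brassard-type diene A7. Cycloaddition across the brominated double bond of A6, followed by elimination of the halide and of the ketene-acetal substituents, would aromatise ring A with O5 free, O7 methylated and the prenyl group at C6.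
- Merits: the substitution pattern of ring A, the hardest part of the target, comes from one step without any chemistry at O5, and only one deprotection follows. In this respect it is clearly better than the chosen route, which spends three steps (6 to 8) on the prenyl group.
- Weak points: a 4-pyranone is a vinylogous ester with partial aromatic character and a poor dienophile, unlike the haloquinones for which such dienes are established. Forcing conditions would be needed for a diene that is hydrolytically fragile and, with a substituent at C2, reluctant to adopt the s-cis form. A6 needs its own synthesis with a selective mono-arylation. The orientation of the addition, on which the C6/C8 placement depends, is governed only by the bromine.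
- Comparison: against the shorter endgame the chosen plan sets reactions with close precedent on flavonoid substrates and a regiochemical argument that does not depend on a cycloaddition of uncertain orientation.

**Alternative 3:** Ring C would be cut at O1-C8a and C4-C4a. The product A8, the 5,7-dimethyl ether with ring B as its bis-MOM ether, would come from the silylaryl triflate A9 and the (Z)-3-hydroxy-2-arylacrylate A10. A fluoride source releases the aryne A11 from A9, the enol oxygen of A10 adds to the aryne carbon remote from the flanking methoxy group, and the aryl anion formed beside that methoxy group closes onto the cis ester.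
- Merits: the conditions are mild and nearly neutral, so a prenyl group survives; the two halves are joined convergently; and the methoxy group beside the triple bond controls the orientation of addition reliably.
- Weak points: A9 is a hexasubstituted benzene whose preparation is longer than all the ring A chemistry of the chosen route. The enolate of A10 is ambident, and arynes insert into C-C bonds of β-dicarbonyl compounds, so C-arylation competes with the O-arylation that is needed. A8 has a methyl ether on O5, so a chelation-directed demethylation by a boron or aluminium halide must follow in the presence of the prenyl group and of the O7 methyl ether. That reagent type readily cyclises or hydrohalogenates an ortho-prenylphenol.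
- Comparison: the chosen plan is longer after its key step, but it keeps O5 and O7 distinguished from the first step (benzyl against methyl) and never exposes the prenyl group to a Lewis acid.

Key step: step 3

Remark: 3 and 9 are taken as catalogue compounds; 5 and 12 are racemic at one sp3 carbon that becomes sp2 within the same step, and the target has no stereocentre.

## Route

Step 1
Reactants: 1 2',6'-dihydroxy-4'-methoxyacetophenone
Product: 2 1-[2-(benzyloxy)-6-hydroxy-4-methoxyphenyl]ethan-1-one
Conditions: BnBr (1.05 equiv), K2CO3, acetone, reflux
Reagents that add atoms: benzyl bromide, BrCc1ccccc1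
Why: Williamson etherification; the two hydroxyls of 1 are equivalent, and once one is benzylated the other is locked in a strong hydrogen bond to the ketone and alkylates far more slowly, so the mono-ether should predominate.

Step 2
Reactants: 2 1-[2-(benzyloxy)-6-hydroxy-4-methoxyphenyl]ethan-1-one; 3 2,4-bis(benzyloxy)benzaldehyde
Product: 4 (E)-1-[2-(benzyloxy)-6-hydroxy-4-methoxyphenyl]-3-[2,4-bis(benzyloxy)phenyl]prop-2-en-1-one
Conditions: KOH (50% aq), EtOH/THF, rt
Reagents that add atoms: none
Why: Claisen-Schmidt condensation (aldol addition, then E1cB loss of water) of a methyl ketone with a non-enolisable aldehyde; the conjugated (E)-enone is the thermodynamic product, and strong base keeps the phenoxide from closing to the flavanone.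

Step 3
Reactants: 4 (E)-1-[2-(benzyloxy)-6-hydroxy-4-methoxyphenyl]-3-[2,4-bis(benzyloxy)phenyl]prop-2-en-1-one
Product: 6 5,2',4'-tris(benzyloxy)-7-methoxyisoflavone, via dimethyl acetal 5 (not isolated)
Conditions: Tl(NO3)3·3H2O (1.2 equiv), MeOH/HC(OMe)3/THF (solvent), rt; filter off TlNO3; then 10% aq HCl added to the filtrate, 50 °C
Reagents that add atoms: methanol, CO (supplies the two methoxy groups of 5; both leave again on ring closure, so 6 keeps no reagent atom)
Why: This is the oxidative 1,2-aryl rearrangement of a 2'-hydroxychalcone by Tl(NO3)3, the laboratory counterpart of the aryl shift of isoflavone biosynthesis and the standard chalcone route to isoflavones. Trivalent thallium adds to the enone double bond at the α-carbon while methanol adds at the benzylic β-carbon, which the 2,4-bis(benzyloxy)phenyl group stabilises. The electron-rich aryl group then shifts from the β- to the α-carbon through a phenonium ion as monovalent thallium leaves (C3-C1' bond), and methanol traps the resulting oxocarbenium ion as the dimethyl acetal 5. After removal of TlNO3, acid ionises the acetal and the free ring A phenol attacks the oxocarbenium carbon in a 6-exo-trig closure (O1-C2 bond, ring C); loss of methanol from the 2-methoxyisoflavanone gives the pyranone. No stereocentre survives: the α-carbon of 5 is formed racemic and becomes sp2 in 6. The step needs aryl rather than aroyl migration, which the ortho and para alkoxy donors of ring B secure, and closure by ring A only, which the benzyl ether on O2' secures by keeping that oxygen from attacking the acetal to give a 3-aroylbenzofuran. Chemoselectivity rests on the absence of any isolated alkene, which is why the prenyl group is introduced later; the benzyl ethers should withstand HNO3 in methanol and the dilute HCl of the closure, and partial loss of the 5-O-benzyl group would be harmless because step 4 removes it anyway.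

Step 4
Reactants: 6 5,2',4'-tris(benzyloxy)-7-methoxyisoflavone
Product: 7 5,2',4'-trihydroxy-7-methoxyisoflavone
Conditions: H2 (1 atm), 10% Pd/C, THF/MeOH, rt
Reagents that add atoms: none
Why: Hydrogenolysis of three aryl benzyl ethers; benzylic C-O cleavage on Pd/C is much faster than reduction of the vinylogous-ester C2=C3 bond, and the reaction is stopped once three equivalents of H2 are taken up.

Step 5
Reactants: 7 5,2',4'-trihydroxy-7-methoxyisoflavone
Product: 8 5-hydroxy-7-methoxy-2',4'-bis(methoxymethoxy)isoflavone
Conditions: MOMCl (2.2 equiv), iPr2NEt, CH2Cl2/DMF, 0 °C to rt
Reagents that add atoms: chloromethyl methyl ether, COCCl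
Why: O-Alkylation (MOM ether formation) of the two free phenols of ring B; the 5-hydroxyl is tied to the C4 carbonyl by a hydrogen bond and is not alkylated under amine base, a selectivity general for 5-hydroxyisoflavones.

Step 6
Reactants: 8 5-hydroxy-7-methoxy-2',4'-bis(methoxymethoxy)isoflavone; 9 3-chloro-3-methylbut-1-yne
Product: 10 7-methoxy-2',4'-bis(methoxymethoxy)-5-[(2-methylbut-3-yn-2-yl)oxy]isoflavone
Conditions: 9 (3 equiv), DBU, CuCl2·2H2O (1 mol%), MeCN, 0 °C to rt
Reagents that add atoms: none
Why: Copper-catalysed propargylic etherification of a phenol: the copper acetylide of 9 ionises to an allenylidene-type electrophile that the phenoxide attacks at the tertiary carbon; O5 is the only free hydroxyl, electron-poor phenols are good substrates for this reaction, and DBU is strong enough to deprotonate the chelated 5-hydroxyl.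

Step 7
Reactants: 10 7-methoxy-2',4'-bis(methoxymethoxy)-5-[(2-methylbut-3-yn-2-yl)oxy]isoflavone
Product: 11 7-methoxy-2',4'-bis(methoxymethoxy)-5-[(2-methylbut-3-en-2-yl)oxy]isoflavone
Conditions: H2 (1 atm), Pd/CaCO3 poisoned with Pb(OAc)2 (Lindlar catalyst), quinoline, EtOAc, rt
Reagents that add atoms: none
Why: Semi-hydrogenation of a terminal alkyne on poisoned palladium; quinoline suppresses over-reduction, the conjugated C2=C3 bond is inert on this catalyst, and room temperature keeps 11 from rearranging before the catalyst is removed.

Step 8
Reactants: 11 7-methoxy-2',4'-bis(methoxymethoxy)-5-[(2-methylbut-3-en-2-yl)oxy]isoflavone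
Product: 13 5-hydroxy-7-methoxy-2',4'-bis(methoxymethoxy)-6-(3-methylbut-2-en-1-yl)isoflavone, via cyclohexadienone 12 (not isolated)
Conditions: toluene, 110 °C
Reagents that add atoms: none
Why: Aromatic Claisen rearrangement: the [3,3] shift moves the allyl unit from O5 to C6, the only ortho carbon bearing hydrogen, with allylic inversion so that the CH2 terminus bonds to the ring and the 3-methylbut-2-enyl group results; dienone 12 enolises to the phenol, which the hydrogen bond to C4=O stabilises. Tertiary allyl aryl ethers rearrange at much lower temperature than simple allyl ethers.

Step 9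
Reactants: 13 5-hydroxy-7-methoxy-2',4'-bis(methoxymethoxy)-6-(3-methylbut-2-en-1-yl)isoflavone
Product: 14 7-O-methylluteone
Conditions: 3 M aq HCl/MeOH, 40 °C
Reagents that add atoms: none
Why: Acid-catalysed acetal exchange removes both MOM ethers as dimethoxymethane; dilute acid at modest temperature is the usual way to unmask prenylated polyphenols without adding the ortho hydroxyl to the alkene.

## Compound list

1 | 2',6'-dihydroxy-4'-methoxyacetophenone | COc1cc(O)c(C(C)=O)c(O)c1 | starting material
2 | 1-[2-(benzyloxy)-6-hydroxy-4-methoxyphenyl]ethan-1-one | COc1cc(O)c(C(C)=O)c(OCc2ccccc2)c1 | intermediate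
3 | 2,4-bis(benzyloxy)benzaldehyde | O=Cc1ccc(OCc2ccccc2)cc1OCc1ccccc1 | starting material
4 | (E)-1-[2-(benzyloxy)-6-hydroxy-4-methoxyphenyl]-3-[2,4-bis(benzyloxy)phenyl]prop-2-en-1-one | COc1cc(O)c(C(=O)/C=C/c2ccc(OCc3ccccc3)cc2OCc2ccccc2)c(OCc2ccccc2)c1 | intermediate
5 | 1-[2-(benzyloxy)-6-hydroxy-4-methoxyphenyl]-2-[2,4-bis(benzyloxy)phenyl]-3,3-dimethoxypropan-1-one (racemic) | COc1cc(O)c(C(=O)C(C(OC)OC)c2ccc(OCc3ccccc3)cc2OCc2ccccc2)c(OCc2ccccc2)c1 | intermediate
6 | 5,2',4'-tris(benzyloxy)-7-methoxyisoflavone | COc1cc2occ(-c3ccc(OCc4ccccc4)cc3OCc3ccccc3)c(=O)c2c(OCc2ccccc2)c1 | intermediate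
7 | 5,2',4'-trihydroxy-7-methoxyisoflavone | COc1cc2occ(-c3ccc(O)cc3O)c(=O)c2c(O)c1 | intermediate
8 | 5-hydroxy-7-methoxy-2',4'-bis(methoxymethoxy)isoflavone | COc1cc2occ(-c3ccc(OCOC)cc3OCOC)c(=O)c2c(O)c1 | intermediate
9 | 3-chloro-3-methylbut-1-yne | C#CC(C)(C)Cl | starting material
10 | 7-methoxy-2',4'-bis(methoxymethoxy)-5-[(2-methylbut-3-yn-2-yl)oxy]isoflavone | COc1cc2occ(-c3ccc(OCOC)cc3OCOC)c(=O)c2c(OC(C)(C)C#C)c1 | intermediate
11 | 7-methoxy-2',4'-bis(methoxymethoxy)-5-[(2-methylbut-3-en-2-yl)oxy]isoflavone | COc1cc2occ(-c3ccc(OCOC)cc3OCOC)c(=O)c2c(OC(C)(C)C=C)c1 | intermediate
12 | 3-[2,4-bis(methoxymethoxy)phenyl]-7-methoxy-6-(3-methylbut-2-en-1-yl)-4H-chromene-4,5(6H)-dione (racemic) | COC1=CC2=C(C(=O)C1CC=C(C)C)C(=O)C(c1ccc(OCOC)cc1OCOC)=CO2 | intermediate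
13 | 5-hydroxy-7-methoxy-2',4'-bis(methoxymethoxy)-6-(3-methylbut-2-en-1-yl)isoflavone | COc1cc2occ(-c3ccc(OCOC)cc3OCOC)c(=O)c2c(O)c1CC=C(C)C | intermediate
14 | 7-O-methylluteone, 3-(2,4-dihydroxyphenyl)-5-hydroxy-7-methoxy-6-(3-methylbut-2-en-1-yl)-4H-chromen-4-one | COc1cc2occ(-c3ccc(O)cc3O)c(=O)c2c(O)c1CC=C(C)C | target

## Step count and least certain steps

Total step count: 9. Longest linear sequence: 9 steps (1 to 14; 3 and 9 enter as purchased compounds).

**Step 3 (key step).** What may go wrong: oxidative closure of the free ring A phenol onto the thallated adduct (aurone-type cyclisation) or oxidation of the electron-rich ring A may compete with aryl migration, and closure of the acetal may stall. Fallback, setting out from 2 and returning at 6: 2 is condensed with N,N-dimethylformamide dimethyl acetal (neat, 90 °C) to (E)-1-[2-(benzyloxy)-6-hydroxy-4-methoxyphenyl]-3-(dimethylamino)prop-2-en-1-one F1. Iodine in CHCl3 should cyclise this to 5-(benzyloxy)-3-iodo-7-methoxy-4H-chromen-4-one F2. Suzuki-Miyaura coupling of F2 with [2,4-bis(benzyloxy)phenyl]boronic acid (Pd(PPh3)4, Na2CO3, DME/H2O, 80 °C) should then give 6. Here the aryl-C3 bond comes from cross-coupling instead of migration.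

**Step 6.** What may go wrong: O-alkylation of the hydrogen-bonded, hindered 5-phenol by a tertiary electrophile may be slow, so that elimination of HCl from 9 outruns ether formation. Fallback, setting out from 8 and returning at 13 (it also bypasses steps 7 and 8): iodination of 8 with benzyltrimethylammonium dichloroiodate and CaCO3 in CH2Cl2/MeOH at rt, directed ortho to the free 5-hydroxyl on the phloroglucinol-type ring, should give 5-hydroxy-6-iodo-7-methoxy-2',4'-bis(methoxymethoxy)isoflavone F3. Stille coupling of F3 with tributyl(3-methylbut-2-en-1-yl)stannane (Pd(PPh3)4, DMF, 90 °C) should then give 13. This replaces the O5-to-C6 transfer by a direct C-C coupling; its own weak point is C6/C8 selectivity in the iodination, which is why it is not the first choice.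

**Step 9.** What may go wrong: acid-catalysed addition of the 5-hydroxyl to the prenyl double bond (closure to a dimethyldihydropyran ring), or hydration of the alkene, while the MOM ethers are being cleaved. Fallback, setting out from 10 and returning at 14: the order is changed so that acid never meets the prenyl/phenol pair. The MOM ethers of 10 are removed first (HCl, MeOH, rt; a tertiary propargylic ether ionises far less readily than a MOM acetal) to give 2',4'-dihydroxy-7-methoxy-5-[(2-methylbut-3-yn-2-yl)oxy]isoflavone F4. Semi-hydrogenation (H2, Pd/CaCO3 poisoned with Pb(OAc)2, quinoline, EtOAc) gives 2',4'-dihydroxy-7-methoxy-5-[(2-methylbut-3-en-2-yl)oxy]isoflavone F5. The Claisen rearrangement of F5 in toluene at 110 °C then delivers 14 under neutral conditions as the last step.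

**Step 1.** What may go wrong: over-alkylation to the bis-ether or incomplete conversion, so that the mono-ether is hard to obtain pure. Fallback, setting out from 1 and returning at 2: exhaustive benzylation (BnBr in excess, K2CO3, DMF, 60 °C) gives 1-[2,6-bis(benzyloxy)-4-methoxyphenyl]ethan-1-one F6. Chelation-controlled cleavage of one ortho benzyl ether with MgBr2·OEt2 in toluene/Et2O at reflux should then give 2; the magnesium phenoxide chelate formed after the first cleavage protects the second ether.

## Further compounds

F1 | step 3 | (E)-1-[2-(benzyloxy)-6-hydroxy-4-methoxyphenyl]-3-(dimethylamino)prop-2-en-1-one | COc1cc(O)c(C(=O)/C=C/N(C)C)c(OCc2ccccc2)c1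
F2 | step 3 | 5-(benzyloxy)-3-iodo-7-methoxy-4H-chromen-4-one | COc1cc2occ(I)c(=O)c2c(OCc2ccccc2)c1
F3 | step 6 | 5-hydroxy-6-iodo-7-methoxy-2',4'-bis(methoxymethoxy)isoflavone | COc1cc2occ(-c3ccc(OCOC)cc3OCOC)c(=O)c2c(O)c1I
F4 | step 9 | 2',4'-dihydroxy-7-methoxy-5-[(2-methylbut-3-yn-2-yl)oxy]isoflavone | COc1cc2occ(-c3ccc(O)cc3O)c(=O)c2c(OC(C)(C)C#C)c1
F5 | step 9 | 2',4'-dihydroxy-7-methoxy-5-[(2-methylbut-3-en-2-yl)oxy]isoflavone | COc1cc2occ(-c3ccc(O)cc3O)c(=O)c2c(OC(C)(C)C=C)c1
F6 | step 1 | 1-[2,6-bis(benzyloxy)-4-methoxyphenyl]ethan-1-one | COc1cc(OCc2ccccc2)c(C(C)=O)c(OCc2ccccc2)c1
A1 | alternative 1 | 7-methoxy-5,2',4'-tris(methoxymethoxy)-6-(3-methylbut-2-en-1-yl)isoflavone | COCOc1c(CC=C(C)C)c(OC)cc2occ(-c3ccc(OCOC)cc3OCOC)c(=O)c12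
A2 | alternative 1 | 7-methoxy-5-(methoxymethoxy)-2,2-dimethyl-6-(3-methylbut-2-en-1-yl)-4H-1,3-benzodioxin-4-one | COCOc1c(CC=C(C)C)c(OC)cc2OC(C)(C)OC(=O)c12
A3 | alternative 1 | 3-methoxy-5-(methoxymethoxy)-4-(3-methylbut-2-en-1-yl)-6-(oxomethylidene)cyclohexa-2,4-dien-1-one | O=C=C1C(=O)C=C(OC)C(CC=C(C)C)=C1OCOC
A4 | alternative 1 | (E)-4-{2-[2,4-bis(methoxymethoxy)phenyl]ethenyl}morpholine | COCOc1ccc(/C=C/N2CCOCC2)c(OCOC)c1
A5 | alternative 2 | 5-hydroxy-7-methoxy-2',4'-bis(methoxymethoxy)-6-(3-methylbut-2-en-1-yl)isoflavone (identical with 13) | COc1cc2occ(-c3ccc(OCOC)cc3OCOC)c(=O)c2c(O)c1CC=C(C)C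
A6 | alternative 2 | 3-[2,4-bis(methoxymethoxy)phenyl]-5-bromo-4H-pyran-4-one | COCOc1ccc(-c2cocc(Br)c2=O)c(OCOC)c1
A7 | alternative 2 | {[1,3-dimethoxy-2-(3-methylbut-2-en-1-yl)buta-1,3-dien-1-yl]oxy}trimethylsilane (ketene acetal geometry not defined) | C=C(OC)C(CC=C(C)C)=C(OC)O[Si](C)(C)C
A8 | alternative 3 | 5,7-dimethoxy-2',4'-bis(methoxymethoxy)-6-(3-methylbut-2-en-1-yl)isoflavone | COc1cc2occ(-c3ccc(OCOC)cc3OCOC)c(=O)c2c(OC)c1CC=C(C)C
A9 | alternative 3 | 2,4-dimethoxy-3-(3-methylbut-2-en-1-yl)-6-(trimethylsilyl)phenyl trifluoromethanesulfonate | COc1cc([Si](C)(C)C)c(OS(=O)(=O)C(F)(F)F)c(OC)c1CC=C(C)C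
A10 | alternative 3 | methyl (Z)-2-[2,4-bis(methoxymethoxy)phenyl]-3-hydroxyprop-2-enoate | COCOc1ccc(/C(C(=O)OC)=C/O)c(OCOC)c1
A11 | alternative 3 | 3,5-dimethoxy-4-(3-methylbut-2-en-1-yl)benzyne | COC1=C(CC=C(C)C)C(OC)=CC#C1
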